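Late in the south-east run, between 6.00 min and 50.0 min, G and E (percent of the G charged) fall together, and G minus E reads 20 percentage points, then 21 points. You are taking over Tuesday's and Friday's flasks, and that gap is what I reckon them by.

in all of them: G 1.7 M

| flask | Q | X | remark | time |
|---|---|---|---|---|
| south-east | 1.36 M | 0.051 M | run made earlier |  |
| west | 1.36 M | 0.068 M | run made earlier |  |
| Tuesday's | 1.40 M | 0.0340 M |  | 80 min |
| Friday's | 1.80 M | 0.0340 M |  | 80 min |

| run | time / min | G / % | E / % |
|---|---|---|---|
| south-east | 6.00 | 57.8 | 37.7 |
| south-east | 15.0 | 54.2 | 34.2 |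
| south-east | 20.0 | 52.3 | 32.6 |
| south-east | 30.0 | 49.0 | 29.0 |
| south-east | 40.0 | 46.4 | 26.8 |
| south-east | 50.0 | 44.7 | 24.0 |
| west | 6.00 | 57.1 | 37.3 |
| west | 15.0 | 54.1 | 33.6 |
| west | 20.0 | 52.6 | 31.8 |
| west | 30.0 | 49.1 | 29.5 |
| west | 40.0 | 46.9 | 26.5 |
| west | 50.0 | 44.5 | 24.1 |

(each reading ± 0.3 percentage points)

1. part of the G that has reacted at the end, Tuesday's
2. part of the G that has reacted at the end, Friday's
3. what raising the concentration of Q from its lowest to its highest value here does to the part of the G that has reacted (changes below 5 percentage points count as none) (it falls / no change / it rises)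

- the earlier runs were read with a standard deviation of 0.3 points

By the first reading of the south-east run, 0.717 M of G had gone, about half of the Q charged. So I count two Q per E, leave X out of the count, and start E at c(Q)/(2c(G)) of the charge. After that, I take it, G and E leave in pairs at rate κ·G·E. The gap then holds at 1 − c(Q)/c(G), in both earlier runs 20.0%, and the rate integrates in closed form: ln(G/E) climbs in a straight line whose slope is κ times the gap. The first and last readings of both earlier runs give, as a reading with their scatter, the pair constant κ, that slope over the gap with G and E as fractions of the charge: 0.02171 /min. My reckoning for 80 min: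

| Flask | Gap | G/E | G reacted |
|---|---|---|---|
| Tuesday's | 17.6% | 1.94 | 63.6% |
| Friday's | −5.88% | 0.803 | 76.1% |

Don't touch the Q charge of Tuesday's flask: 0.400 M more, as in Friday's, turns the gap negative and, by my reckoning, lifts the reacted part by 12 points.

The forecast gives 63% (57% to 67%) for Tuesday's and 72% (65% to 78%) for Friday's, below my Friday's figure, and says it rises: “This drain pulls G down as well.”

The flasks give 62.3% on Tuesday's and 74.3% on Friday's: it rises, by 12 points.

    G + Q ⇌ L + E (K = 2.30, k = 0.0150 /M/s)
    Q + L ⇌ J, settled at all times (K = 5800 /M)
    Q + X → D (k = 0.0100 /M/s)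
    G + E → Z (k = 1.90 × 10⁻⁴ /M/s)

In Tuesday's flask at the end, the reversible step alone relaxes with a half-life of 0.956 min, short against 80 min. In the same flask at 0.259 min, the forward rate of that step alone uses G 160 times as fast as G + E → Z does, and at the end Q, the limiting reagent, stands at 0.37% of its charge unbound, with G/E at 1.87 against the reckoned 1.94. For Tuesday's flask read at 5.0 h, κ gives G/E 4.51 and 77.3% reacted; that flask holds G 23.4%, E 6.02%, and has reacted 76.6%.

The numbers in the tables come from a simulation with made-up constants; scatter was added.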